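**Plan**

- Numbering (germacranolide): ring C1–C10 with C1=C10, C4=C5, C6–O (lactone), C8–O (methacrylate), C9–OAc; lactone carbons C11–C13; ester carbon C14; CH2OH carbon C15.
- Retrosynthesis: after removing the acyl and silyl groups, the ten-membered ring is cut at C9–C10. C9 is a carbinol next to C10, the α-carbon of the C1=C10/C14 enoate, so this bond is the addition of a C10 alkenyl metal (from a Z-α-iodoenoate) to a C9 aldehyde. The ring-cis C1=C10 bond holds C2 and C9 on the same side.
- The seco chain is then cut at C6–C7 and at the O6–C12 lactone bond. This gives an achiral enal (C1–C6, C10, C14, C15) and a bromomethyl dihydropyranone (C7–C9, C11–C13) whose six-membered lactone holds O9.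
- Forward: an indium Barbier reaction joins the fragments at C6–C7; δ-to-γ translactonization builds the five-membered lactone and frees C9–OH; oxidation; Nozaki–Hiyama–Kishi closure of the ten-membered ring; then acetate, methacrylate and desilylation.
- Stereochemistry: C8 comes from (S)-but-3-ene-1,2-diol. C7 and C6 follow from it in the Barbier step (attack anti to the C8 ether, chair transition state). C9 follows from C8 in the ring closure. C4=C5 comes from directed trans-hydroalumination/iodination and Suzuki coupling with retention. C1=C10 comes from a Z-selective iodo-Wittig reaction and retention in the ring closure.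

Key step: step 13

**Route**

Step 1
Reactants: 1 but-2-yne-1,4-diol
Product: 2 4-[(tert-butyldimethylsilyl)oxy]but-2-yn-1-ol
Conditions: NaH (1.0 equiv), THF, 0 °C to rt; TBSCl (1.0 equiv)
Reagents that add atoms: tert-butyldimethylsilyl chloride, CC(C)(C)[Si](C)(C)Cl
Why: Monosilylation of a symmetric diol through its sparingly soluble monosodium alkoxide should give the mono ether and keep one propargylic hydroxyl to direct the next step.

Step 2
Reactants: 2 4-[(tert-butyldimethylsilyl)oxy]but-2-yn-1-ol
Product: 4 (Z)-4-[(tert-butyldimethylsilyl)oxy]-3-iodobut-2-en-1-ol, via alkenylalanate 3 (not isolated)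
Conditions: NaAlH2(OCH2CH2OMe)2 (Red-Al), THF, 0 °C; then I2, THF, −78 °C to 0 °C
Reagents that add atoms: iodine, II
Why: Hydroxyl-directed trans-hydroalumination of the propargylic alcohol places aluminium on the distal alkyne carbon inside a five-membered alkoxyalanate, and iodinolysis with retention should give the Z-iodoalkene with iodine cis to CH2OH (future C6) and CH2OTBS (future C15) trans to it, the low temperature keeping the β-silyloxy alanate from eliminating to an allene.

Step 3
Reactants: 4 (Z)-4-[(tert-butyldimethylsilyl)oxy]-3-iodobut-2-en-1-ol; 5 3,3-diethoxyprop-1-ene (acrolein diethyl acetal)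
Product: 7 (E)-3-{[(tert-butyldimethylsilyl)oxy]methyl}-6,6-diethoxyhex-2-en-1-ol, via alkylborane 6 (not isolated)
Conditions: 5, 9-BBN, THF, 0 °C to rt; then 4, Pd(dppf)Cl2 (cat.), AsPh3 (cat.), Cs2CO3, DMF/H2O, rt
Reagents that add atoms: none
Why: Anti-Markovnikov hydroboration of the vinyl acetal followed by B-alkyl Suzuki–Miyaura coupling with the alkenyl iodide proceeds with retention of alkene geometry, so the new C3 chain should end cis to CH2OH (C6), as the ring-cis C4=C5 bond requires.

Step 4
Reactants: 7 (E)-3-{[(tert-butyldimethylsilyl)oxy]methyl}-6,6-diethoxyhex-2-en-1-ol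
Product: 8 (E)-4-{[(tert-butyldimethylsilyl)oxy]methyl}-6-hydroxyhex-4-enal
Conditions: PPTS (cat.), acetone/H2O, rt
Reagents that add atoms: water, O
Why: Acid-catalysed hydrolysis of the acyclic diethyl acetal is faster than cleavage of the primary silyl ether under these buffered conditions and should free the C1 aldehyde.

Step 5
Reactants: 8 (E)-4-{[(tert-butyldimethylsilyl)oxy]methyl}-6-hydroxyhex-4-enal; 9 methyl (triphenyl-λ5-phosphanylidene)acetate
Product: 11 methyl (2Z,6E)-6-{[(tert-butyldimethylsilyl)oxy]methyl}-8-hydroxy-2-iodoocta-2,6-dienoate, via iodo ylide 10 (not isolated)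
Conditions: 9, NIS, CH2Cl2, −20 °C; then 8, −20 °C to rt
Reagents that add atoms: N-iodosuccinimide, O=C1CCC(=O)N1I
Why: Iodination of the stabilized ylide gives the α-iodo ylide, whose Wittig reaction with the aliphatic aldehyde should place the ester trans to the chain (Z-α-iodoenoate, iodine cis to C2) as stabilized ylides do, the allylic hydroxyl being inert.

Step 6
Reactants: 11 methyl (2Z,6E)-6-{[(tert-butyldimethylsilyl)oxy]methyl}-8-hydroxy-2-iodoocta-2,6-dienoate
Product: 12 methyl (2Z,6E)-6-{[(tert-butyldimethylsilyl)oxy]methyl}-2-iodo-8-oxoocta-2,6-dienoate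
Conditions: Dess–Martin periodinane, CH2Cl2, 0 °C to rt
Reagents that add atoms: none
Why: Dess–Martin oxidation of the allylic alcohol under non-basic conditions should give the enal without isomerizing either alkene.

Step 7
Reactants: 13 (S)-but-3-ene-1,2-diol
Product: 14 (4S)-2-(4-methoxyphenyl)-4-vinyl-1,3-dioxolane (both epimers at the acetal carbon)
Conditions: 4-MeOC6H4CH(OMe)2, CSA (cat.), CH2Cl2, rt
Reagents that add atoms: 4-methoxybenzaldehyde dimethyl acetal, COC(OC)c1ccc(OC)cc1
Why: Acid-catalysed transacetalization of the 1,2-diol leaves the carbinol stereocenter (future C8) untouched.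

Step 8
Reactants: 14 (4S)-2-(4-methoxyphenyl)-4-vinyl-1,3-dioxolane
Product: 15 (S)-2-[(4-methoxybenzyl)oxy]but-3-en-1-ol
Conditions: i-Bu2AlH, CH2Cl2, −78 °C to 0 °C
Reagents that add atoms: none
Why: In this regioselective reductive opening of a 4-methoxybenzylidene acetal the aluminium binds the less hindered primary oxygen and hydride reduces the resulting oxocarbenium ion, so the PMB group should stay on the secondary oxygen.

Step 9
Reactants: 15 (S)-2-[(4-methoxybenzyl)oxy]but-3-en-1-ol; 16 2-(bromomethyl)prop-2-enoic acid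
Product: 17 (S)-2-[(4-methoxybenzyl)oxy]but-3-en-1-yl 2-(bromomethyl)prop-2-enoate
Conditions: DCC, DMAP (cat.), CH2Cl2, 0 °C
Reagents that add atoms: none
Why: Steglich esterification of the primary alcohol at low temperature should proceed without displacement of the allylic bromide.

Step 10
Reactants: 17 (S)-2-[(4-methoxybenzyl)oxy]but-3-en-1-yl 2-(bromomethyl)prop-2-enoate
Product: 18 (S)-3-(bromomethyl)-5-[(4-methoxybenzyl)oxy]-5,6-dihydro-2H-pyran-2-one
Conditions: second-generation Grubbs catalyst (H2IMes)(PCy3)Cl2Ru=CHPh (cat.), CH2Cl2 (0.01 M), 40 °C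
Reagents that add atoms: none
Why: Ring-closing metathesis between the vinyl group and the 1,1-disubstituted acrylate closes the six-membered unsaturated lactone, in which C8 and C12 are necessarily cis on the new C7=C11 bond, driven by loss of ethene.

Step 11
Reactants: 18 (S)-3-(bromomethyl)-5-[(4-methoxybenzyl)oxy]-5,6-dihydro-2H-pyran-2-one; 12 methyl (2Z,6E)-6-{[(tert-butyldimethylsilyl)oxy]methyl}-2-iodo-8-oxoocta-2,6-dienoate
Product: 20 methyl (2Z,6E)-6-{[(tert-butyldimethylsilyl)oxy]methyl}-7-{(2R,3S)-3-[(1S)-2-hydroxy-1-[(4-methoxybenzyl)oxy]ethyl]-4-methylene-5-oxotetrahydrofuran-2-yl}-2-iodohepta-2,6-dienoate, via δ-lactone adduct 19 (not isolated)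
Conditions: In powder, THF/H2O (3:1), rt; then PPTS (cat.), CH2Cl2, rt
Reagents that add atoms: none
Why: In this indium-mediated Barbier allylation of the 2-(bromomethyl)acrylate type the allylindium should add through its γ-carbon C7 to the enal on the ring face anti to the C8 PMB ether and through a chair Zimmerman–Traxler transition state (enal substituent equatorial, ring-locked E-type allyl unit), which sets C7 trans to O8 and C6 anti to C8, and acid-catalysed translactonization of the δ-lactone to the more stable trans-fused γ-lactone then frees the C9 hydroxyl.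

Step 12
Reactants: 20 the γ-lactone alcohol of step 11
Product: 21 methyl (2Z,6E)-6-{[(tert-butyldimethylsilyl)oxy]methyl}-2-iodo-7-{(2R,3S)-3-[(1S)-1-[(4-methoxybenzyl)oxy]-2-oxoethyl]-4-methylene-5-oxotetrahydrofuran-2-yl}hepta-2,6-dienoate
Conditions: Dess–Martin periodinane, CH2Cl2, 0 °C to rt
Reagents that add atoms: none
Why: Dess–Martin oxidation of the primary alcohol under non-basic conditions should give the α-alkoxy aldehyde without epimerization at C8 and without touching the alkenes or the iodide.

Step 13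
Reactants: 21 the C9 aldehyde / C10 iodide of step 12
Product: 22 methyl (6R,7S,8S,9S)-15-[(tert-butyldimethylsilyl)oxy]-9-hydroxy-8-[(4-methoxybenzyl)oxy]germacra-1(10),4,11(13)-trien-12,6-olid-14-oate (both ring alkenes ring-cis)
Conditions: CrCl2 (10 equiv), NiCl2 (cat.), degassed DMSO (0.003 M), rt
Reagents that add atoms: none
Why: CrCl2 reduces NiCl2 to zerovalent nickel, which inserts into the C10–I bond; transmetallation gives the ester-substituted alkenylchromium (trivalent chromium), which adds to the C9 aldehyde, so C9–C10 forms with retention at C10 (C9 cis to C2, ester trans). The closest known reaction type is the intramolecular Nozaki–Hiyama–Kishi coupling of alkenyl iodides with aldehydes used to close medium and large carbocycles. The ten-membered carbocycle closes in an exo-trig mode at the aldehyde carbonyl, the oxygen ending outside the ring as the chromium alkoxide. The new C9 stereocenter is controlled by C8: chromium bridging the aldehyde oxygen and the C8 PMB ether oxygen (Cram chelate), or equally the transition state with both oxygens turned outward from the forming ring, exposes the aldehyde face that gives the 9S carbinol with O9 trans to O8. The step needs cyclization over oligomerization and C–I insertion over attack on the enoate, the lactone or its methylene group: high dilution together with the rigid trans-fused lactone and the ring-cis C4=C5 bond, which bring C9 and C10 together, should secure the first, and the mildness of the organochromium the second.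

Step 14
Reactants: 22 the macrocyclic C9 alcohol of step 13
Product: 23 methyl (6R,7S,8S,9S)-9-acetoxy-15-[(tert-butyldimethylsilyl)oxy]-8-[(4-methoxybenzyl)oxy]germacra-1(10),4,11(13)-trien-12,6-olid-14-oate
Conditions: Ac2O, pyridine, DMAP (cat.), CH2Cl2, 0 °C to rt
Reagents that add atoms: acetic anhydride, CC(=O)OC(C)=O
Why: DMAP-catalysed acetylation should esterify the secondary allylic C9 hydroxyl, the only free hydroxyl in the molecule.

Step 15
Reactants: 23 the C9 acetate of step 14
Product: 24 methyl (6R,7R,8S,9S)-9-acetoxy-15-[(tert-butyldimethylsilyl)oxy]-8-hydroxygermacra-1(10),4,11(13)-trien-12,6-olid-14-oate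
Conditions: DDQ, CH2Cl2/pH 7 buffer (10:1), 0 °C to rt
Reagents that add atoms: none
Why: DDQ oxidizes the PMB ether to its benzylic oxocarbenium ion, whose hydrolysis frees the C8 hydroxyl under neutral conditions that should leave the silyl ether, the esters and the alkenes alone.

Step 16
Reactants: 24 the C8 alcohol of step 15
Product: 25 methyl (6R,7S,8S,9S)-9-acetoxy-15-[(tert-butyldimethylsilyl)oxy]-8-(methacryloyloxy)germacra-1(10),4,11(13)-trien-12,6-olid-14-oate
Conditions: methacrylic anhydride, Et3N, DMAP (cat.), CH2Cl2, 0 °C to rt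
Reagents that add atoms: methacrylic anhydride, C=C(C)C(=O)OC(=O)C(C)=C
Why: DMAP-catalysed acylation of the C8 hydroxyl with the anhydride at low temperature should be fast enough to outrun 1,2-acetyl migration from O9.

Step 17
Reactants: 25 the silyl ether of step 16
Product: 26 CNP0179134.2, methyl (6R,7S,8S,9S)-9-acetoxy-15-hydroxy-8-(methacryloyloxy)germacra-1(10),4,11(13)-trien-12,6-olid-14-oate
Conditions: HF·pyridine, pyridine/THF, 0 °C to rt
Reagents that add atoms: none
Why: Fluoride cleavage of the primary silyl ether under buffered, non-basic conditions should leave the three esters, the lactone and the Michael acceptors intact.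

**Compound list**

1 | but-2-yne-1,4-diol | OCC#CCO | starting material
2 | 4-[(tert-butyldimethylsilyl)oxy]but-2-yn-1-ol | OCC#CCO[Si](C)(C)C(C)(C)C | intermediate
3 | sodium cyclic alkenylalanate: 2,2-bis(2-methoxyethoxy)-3-{[(tert-butyldimethylsilyl)oxy]methyl}-2,5-dihydro-1,2-oxaluminol-2-uide | [Na+].COCCO[Al-]1(OCCOC)OCC=C1CO[Si](C)(C)C(C)(C)C | intermediate (not isolated)
4 | (Z)-4-[(tert-butyldimethylsilyl)oxy]-3-iodobut-2-en-1-ol | OC/C=C(\I)CO[Si](C)(C)C(C)(C)C | intermediate
5 | 3,3-diethoxyprop-1-ene (acrolein diethyl acetal) | C=CC(OCC)OCC | starting material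
6 | 9-(3,3-diethoxypropyl)-9-borabicyclo[3.3.1]nonane | CCOC(CCB1C2CCCC1CCC2)OCC | intermediate (not isolated)
7 | (E)-3-{[(tert-butyldimethylsilyl)oxy]methyl}-6,6-diethoxyhex-2-en-1-ol | OC/C=C(/CO[Si](C)(C)C(C)(C)C)CCC(OCC)OCC | intermediate
8 | (E)-4-{[(tert-butyldimethylsilyl)oxy]methyl}-6-hydroxyhex-4-enal | OC/C=C(/CO[Si](C)(C)C(C)(C)C)CCC=O | intermediate
9 | methyl (triphenyl-λ5-phosphanylidene)acetate | COC(=O)C=P(c1ccccc1)(c1ccccc1)c1ccccc1 | starting material
10 | methyl iodo(triphenyl-λ5-phosphanylidene)acetate | COC(=O)C(I)=P(c1ccccc1)(c1ccccc1)c1ccccc1 | intermediate (not isolated)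
11 | methyl (2Z,6E)-6-{[(tert-butyldimethylsilyl)oxy]methyl}-8-hydroxy-2-iodoocta-2,6-dienoate | OC/C=C(/CO[Si](C)(C)C(C)(C)C)CC/C=C(/C(=O)OC)I | intermediate
12 | methyl (2Z,6E)-6-{[(tert-butyldimethylsilyl)oxy]methyl}-2-iodo-8-oxoocta-2,6-dienoate | O=C/C=C(/CO[Si](C)(C)C(C)(C)C)CC/C=C(/C(=O)OC)I | intermediate
13 | (S)-but-3-ene-1,2-diol | C=C[C@H](O)CO | starting material
14 | (4S)-2-(4-methoxyphenyl)-4-vinyl-1,3-dioxolane (both acetal epimers) | C=C[C@H]1COC(c2ccc(OC)cc2)O1 | intermediate
15 | (S)-2-[(4-methoxybenzyl)oxy]but-3-en-1-ol | C=C[C@H](OCc1ccc(OC)cc1)CO | intermediate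
16 | 2-(bromomethyl)prop-2-enoic acid | OC(=O)C(=C)CBr | starting material
17 | (S)-2-[(4-methoxybenzyl)oxy]but-3-en-1-yl 2-(bromomethyl)prop-2-enoate | C=C[C@H](OCc1ccc(OC)cc1)COC(=O)C(=C)CBr | intermediate
18 | (S)-3-(bromomethyl)-5-[(4-methoxybenzyl)oxy]-5,6-dihydro-2H-pyran-2-one | COc1ccc(CO[C@@H]2COC(=O)C(CBr)=C2)cc1 | intermediate
19 | methyl (2Z,6E,8R)-6-{[(tert-butyldimethylsilyl)oxy]methyl}-8-hydroxy-2-iodo-8-{(4S,5S)-5-[(4-methoxybenzyl)oxy]-3-methylene-2-oxotetrahydro-2H-pyran-4-yl}octa-2,6-dienoate | COc1ccc(CO[C@@H]2COC(=O)C(=C)[C@H]2[C@H](O)/C=C(/CO[Si](C)(C)C(C)(C)C)CC/C=C(/C(=O)OC)I)cc1 | intermediate (not isolated)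
20 | methyl (2Z,6E)-6-{[(tert-butyldimethylsilyl)oxy]methyl}-7-{(2R,3S)-3-[(1S)-2-hydroxy-1-[(4-methoxybenzyl)oxy]ethyl]-4-methylene-5-oxotetrahydrofuran-2-yl}-2-iodohepta-2,6-dienoate | COc1ccc(CO[C@H](CO)[C@H]2C(=C)C(=O)O[C@@H]2/C=C(/CO[Si](C)(C)C(C)(C)C)CC/C=C(/C(=O)OC)I)cc1 | intermediate
21 | methyl (2Z,6E)-6-{[(tert-butyldimethylsilyl)oxy]methyl}-2-iodo-7-{(2R,3S)-3-[(1S)-1-[(4-methoxybenzyl)oxy]-2-oxoethyl]-4-methylene-5-oxotetrahydrofuran-2-yl}hepta-2,6-dienoate | COc1ccc(CO[C@H](C=O)[C@H]2C(=C)C(=O)O[C@@H]2/C=C(/CO[Si](C)(C)C(C)(C)C)CC/C=C(/C(=O)OC)I)cc1 | intermediate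
22 | methyl (6R,7S,8S,9S)-15-[(tert-butyldimethylsilyl)oxy]-9-hydroxy-8-[(4-methoxybenzyl)oxy]germacra-1(10),4,11(13)-trien-12,6-olid-14-oate | COc1ccc(CO[C@H]2[C@H]3C(=C)C(=O)O[C@@H]3/C=C(/CO[Si](C)(C)C(C)(C)C)CC/C=C(/C(=O)OC)[C@@H]2O)cc1 | intermediate
23 | methyl (6R,7S,8S,9S)-9-acetoxy-15-[(tert-butyldimethylsilyl)oxy]-8-[(4-methoxybenzyl)oxy]germacra-1(10),4,11(13)-trien-12,6-olid-14-oate | COc1ccc(CO[C@H]2[C@H]3C(=C)C(=O)O[C@@H]3/C=C(/CO[Si](C)(C)C(C)(C)C)CC/C=C(/C(=O)OC)[C@@H]2OC(C)=O)cc1 | intermediate
24 | methyl (6R,7R,8S,9S)-9-acetoxy-15-[(tert-butyldimethylsilyl)oxy]-8-hydroxygermacra-1(10),4,11(13)-trien-12,6-olid-14-oate | O[C@H]1[C@H]2C(=C)C(=O)O[C@@H]2/C=C(/CO[Si](C)(C)C(C)(C)C)CC/C=C(/C(=O)OC)[C@@H]1OC(C)=O | intermediate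
25 | methyl (6R,7S,8S,9S)-9-acetoxy-15-[(tert-butyldimethylsilyl)oxy]-8-(methacryloyloxy)germacra-1(10),4,11(13)-trien-12,6-olid-14-oate | C=C(C)C(=O)O[C@H]1[C@H]2C(=C)C(=O)O[C@@H]2/C=C(/CO[Si](C)(C)C(C)(C)C)CC/C=C(/C(=O)OC)[C@@H]1OC(C)=O | intermediate
26 | CNP0179134.2, methyl (6R,7S,8S,9S)-9-acetoxy-15-hydroxy-8-(methacryloyloxy)germacra-1(10),4,11(13)-trien-12,6-olid-14-oate | C=C(C)C(=O)O[C@H]1[C@H]2C(=C)C(=O)O[C@@H]2/C=C(/CO)CC/C=C(/C(=O)OC)[C@@H]1OC(C)=O | target

**Totals**

Total step count: 17 steps.
Longest linear sequence: 13 steps (steps 1–6 and 11–17, from but-2-yne-1,4-diol).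

**Steps most likely to fail**

Step 13 (ring closure). The macrocyclic transition state may expose the other face of the C9 aldehyde, and intermolecular coupling competes with closure of the strained ten-membered ring. The fallback sets out from 21 and changes how C9 is set: if the cyclization under the same conditions delivers mainly the C9 epimer, methyl (6R,7S,8S,9R)-15-[(tert-butyldimethylsilyl)oxy]-9-hydroxy-8-[(4-methoxybenzyl)oxy]germacra-1(10),4,11(13)-trien-12,6-olid-14-oate F1, a Mitsunobu esterification with acetic acid (PPh3, DIAD, AcOH, toluene, 0 °C to rt) should invert C9 and install the acetate in one operation. It comes back to the route at 23.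

Step 11 (fragment union). In water the allylindium may react through an open transition state and lose facial or simple diastereoselectivity, and the allylmetal may undergo reductive 1,4-elimination of the PMB-oxy group. The fallback sets out from 18 and replaces the reducing metal by boron: palladium-catalysed borylation (B2pin2, Pd2(dba)3 cat., KOAc, toluene/DMSO, 50 °C) should give the primary allylboronate (S)-5-[(4-methoxybenzyl)oxy]-3-[(4,4,5,5-tetramethyl-1,3,2-dioxaborolan-2-yl)methyl]-5,6-dihydro-2H-pyran-2-one F2. Its allylboration of enal 12 (toluene, rt to 50 °C) runs through a closed six-membered chair transition state and, after aqueous work-up, should give δ-lactone adduct 19, which is translactonized with PPTS as before. It comes back to the route at 20.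

Step 10 (ring-closing metathesis). Metathesis at the 1,1-disubstituted, electron-poor acrylate may be slow, and the allylic bromide may degrade the ruthenium carbene. The fallback sets out from 15 and installs the bromomethyl group after ring closure: acylation with acryloyl chloride (Et3N, CH2Cl2, 0 °C) gives (S)-2-[(4-methoxybenzyl)oxy]but-3-en-1-yl acrylate F3. Ring-closing metathesis of this unhindered diene (second-generation Grubbs catalyst, CH2Cl2, 40 °C) gives (S)-5-[(4-methoxybenzyl)oxy]-5,6-dihydro-2H-pyran-2-one F4. Morita–Baylis–Hillman hydroxymethylation (aqueous formaldehyde, imidazole, THF/H2O, rt) gives (S)-3-(hydroxymethyl)-5-[(4-methoxybenzyl)oxy]-5,6-dihydro-2H-pyran-2-one F5, and CBr4/PPh3 (CH2Cl2, 0 °C) converts the allylic alcohol into the bromide. It comes back to the route at 18.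

**Further compounds**

F1 | step 13 | methyl (6R,7S,8S,9R)-15-[(tert-butyldimethylsilyl)oxy]-9-hydroxy-8-[(4-methoxybenzyl)oxy]germacra-1(10),4,11(13)-trien-12,6-olid-14-oate | COc1ccc(CO[C@H]2[C@H]3C(=C)C(=O)O[C@@H]3/C=C(/CO[Si](C)(C)C(C)(C)C)CC/C=C(/C(=O)OC)[C@H]2O)cc1
F2 | step 11 | (S)-5-[(4-methoxybenzyl)oxy]-3-[(4,4,5,5-tetramethyl-1,3,2-dioxaborolan-2-yl)methyl]-5,6-dihydro-2H-pyran-2-one | COc1ccc(CO[C@@H]2COC(=O)C(CB3OC(C)(C)C(C)(C)O3)=C2)cc1
F3 | step 10 | (S)-2-[(4-methoxybenzyl)oxy]but-3-en-1-yl acrylate | C=C[C@H](OCc1ccc(OC)cc1)COC(=O)C=C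
F4 | step 10 | (S)-5-[(4-methoxybenzyl)oxy]-5,6-dihydro-2H-pyran-2-one | COc1ccc(CO[C@@H]2COC(=O)C=C2)cc1
F5 | step 10 | (S)-3-(hydroxymethyl)-5-[(4-methoxybenzyl)oxy]-5,6-dihydro-2H-pyran-2-one | COc1ccc(CO[C@@H]2COC(=O)C(CO)=C2)cc1
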